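Numbering: C1 is the ring sp2 carbon carrying C7H2OBz, C2 is CHOBz, C3 is CHOAc, C4 and C5 are CHOH, C6 is the vinyl CH. The C3/C4 oxygens lie on one face (β) and the C2/C5 oxygens on the other (α).
Cuts: the three acyl–oxygen bonds go first (acetate on O3, benzoates on O2 and O7). C7 and C2 then return to ester and ketone level and C1=C6 to a saturated β-keto ester. Last, C1–C2 and C1–C6 are cut together, which releases C1 with C7 as ethyl diazoacetate.
Enabling feature: C1 is the only atom of the six-membered carbocycle whose substituent is carbon, and it lies between oxygenated C2 and oxygen-free C6. Without it, C2–C3–C4–C5–C6 form a cyclopentanone (C2 is the carbonyl) whose α-carbons differ sharply: C3 bears oxygen and C6 is a bare methylene. A one-carbon insertion can therefore be steered to the C2–C6 side.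
Forward: the five-membered ring is bought and its C3 and C4 oxygens are added. It is enlarged to the six-membered ring in step 3, the only ring event. The C1=C6 bond and the C2/C7 alcohols follow, and the esters are placed last.
Stereochemistry: C5 comes from the commercial (R)-silyloxy enone. C3 and C4 come from osmylation anti to that silyl ether. C2 comes from hydride attack anti to the acetonide, followed by Mitsunobu inversion with benzoic acid.

Key step: step 3

Remark: 6 is written as its enol. The centres that are erased again in the same flask are left undefined: C1 and C2 of 5, C1 of 7 and 8, selenium of 8, and the orthoester carbon of 14.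

Step 1
Reactants: 1 (R)-4-(tert-butyldimethylsilyloxy)cyclopent-2-en-1-one
Product: 2 (2S,3R,4R)-4-(tert-butyldimethylsilyloxy)-2,3-dihydroxycyclopentan-1-one
Conditions: OsO4 (cat.), N-methylmorpholine N-oxide, citric acid, t-BuOH/H2O, rt
Reagents that add atoms: N-methylmorpholine N-oxide C[N+]1([O-])CCOCC1 (oxygen passed on through OsO4); water O
Why: The OsO4-catalysed syn-dihydroxylation with amine-oxide reoxidation delivers both oxygens to the enone face opposite the bulky C5 silyl ether, which sets C3 and C4 cis to each other and trans to C5, while the citric acid keeps the medium slightly acidic so that turnover on the electron-poor alkene continues and β-elimination of silanol is held back.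

Step 2
Reactants: 2 dihydroxy ketone
Product: 3 (3aS,6R,6aR)-6-(tert-butyldimethylsilyloxy)-2,2-dimethyltetrahydro-4H-cyclopenta[d][1,3]dioxol-4-one
Conditions: Me2C(OMe)2, p-toluenesulfonic acid (cat.), acetone, rt
Reagents that add atoms: 2,2-dimethoxypropane COC(C)(C)OC
Why: Acid-catalysed transketalisation closes the cis-fused dioxolane on the C3/C4 cis-diol without touching a stereocentre and masks both hydroxyls against the diazo ester and the Lewis acid of the next step.

Step 3
Reactants: 3 acetonide-protected silyloxy cyclopentanone; 4 ethyl diazoacetate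
Product: 6 ethyl (3aS,7R,7aR)-7-(tert-butyldimethylsilyloxy)-4-hydroxy-2,2-dimethyl-3a,6,7,7a-tetrahydro-1,3-benzodioxole-5-carboxylate (enol form of the ring-expanded β-keto ester), via diazonium betaine 5 (not isolated)
Conditions: BF3·OEt2, CH2Cl2, −78 to −20 °C; aq NaHCO3
Reagents that add atoms: ethyl diazoacetate 4 CCOC(=O)C=[N+]=[N-]
Why: BF3 activates the C2 carbonyl of 3, the nucleophilic diazo carbon of 4 (the future C1, already carrying C7 as its ester) adds to it to give betaine 5, and the C2–C6 bond that lies antiperiplanar to the diazonium group shifts to that carbon as N2 departs, so that C1–C2 and C1–C6 are both made in one flask. The closest known reaction type is the Lewis acid promoted diazoacetate homologation of cyclic ketones, a Tiffeneau–Demjanov-type ring expansion. The six-membered ring therefore arises by enlargement of the cyclopentane through a 1,2-shift and not by cyclisation of a chain, so no Baldwin mode applies. No lasting stereocentre is formed, because C1 is flattened by enolisation in 6 and C3, C4 and C5 are not touched. The step needs migration of C6 in preference to C3, and the substrate secures this because C3 is the more substituted terminus and its oxygen withdraws electron density from the bond that would have to migrate, whereas C6 is an unhindered methylene. The enolised β-keto ester is held by boron and should not take up a second diazo ester, and the low temperature spares the acetonide and the β-silyloxy ketone.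

Step 4
Reactants: 6 β-keto ester (enol form)
Product: 9 ethyl (3aS,7R,7aR)-7-(tert-butyldimethylsilyloxy)-2,2-dimethyl-4-oxo-3a,4,7,7a-tetrahydro-1,3-benzodioxole-5-carboxylate, via selenide 7 (not isolated), via selenoxide 8 (not isolated)
Conditions: PhSeCl, pyridine, CH2Cl2, 0 °C; wash with aq HCl; then 30% H2O2, CH2Cl2, 0 °C; used at once
Reagents that add atoms: none
Why: Electrophilic α-selenenylation of the enolised β-keto ester at C1 followed by oxidation and selenoxide syn-elimination can only take a hydrogen from C6, the sole neighbouring carbon that carries one, so the C1=C6 bond forms regiospecifically under nearly neutral conditions once the pyridine has been washed out.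

Step 5
Reactants: 9 ene keto ester
Product: 10 (3aR,4R,7R,7aR)-7-(tert-butyldimethylsilyloxy)-5-(hydroxymethyl)-2,2-dimethyl-3a,4,7,7a-tetrahydro-1,3-benzodioxol-4-ol
Conditions: iBu2AlH (excess), CH2Cl2, −78 to 0 °C; aq potassium sodium tartrate
Reagents that add atoms: none
Why: This hydride reduction takes the enone carbonyl in the 1,2-sense and the conjugated ester to the primary allylic alcohol in one operation, and hydride reaches C2 from the α face opposite the cis-fused dioxolane, so the new C2 hydroxyl stands β and cis to O3, as is usual for cyclohexenones flanked by an acetonide.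

Step 6
Reactants: 10 allylic diol
Product: 11 [(3aR,4R,7R,7aR)-7-(tert-butyldimethylsilyloxy)-4-hydroxy-2,2-dimethyl-3a,4,7,7a-tetrahydro-1,3-benzodioxol-5-yl]methyl benzoate
Conditions: PhCOCl (1 equiv), pyridine, CH2Cl2, −40 to 0 °C
Reagents that add atoms: benzoyl chloride O=C(Cl)c1ccccc1
Why: Kinetically controlled O-acylation distinguishes the unhindered primary allylic C7 hydroxyl from the secondary C2 hydroxyl that sits on the face shielded by the dioxolane, and it touches no stereocentre.

Step 7
Reactants: 11 C7 monobenzoate
Product: 12 [(3aR,4S,7R,7aR)-4-(benzoyloxy)-7-(tert-butyldimethylsilyloxy)-2,2-dimethyl-3a,4,7,7a-tetrahydro-1,3-benzodioxol-5-yl]methyl benzoate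
Conditions: PPh3, diisopropyl azodicarboxylate, PhCO2H, toluene, 0 °C to rt
Reagents that add atoms: benzoic acid O=C(O)c1ccccc1
Why: The Mitsunobu reaction turns the β C2 hydroxyl into an oxyphosphonium leaving group that benzoate displaces in the SN2 sense from the open α face, which installs the C2 benzoate and at the same time inverts C2 to the required S configuration, trans to O3.

Step 8
Reactants: 12 protected dibenzoate
Product: 13 [(3R,4S,5S,6S)-6-(benzoyloxy)-3,4,5-trihydroxycyclohex-1-en-1-yl]methyl benzoate
Conditions: CF3CO2H/H2O 9:1, 0 °C to rt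
Reagents that add atoms: none
Why: Acid hydrolysis cleaves the isopropylidene acetal and the secondary silyl ether together while the benzoates are stable to it and every C–O bond at a stereocentre stays intact, so the C3, C4, C5 triol is released in one deprotection.

Step 9
Reactants: 13 triol dibenzoate
Product: 15 [(3R,4S,5S,6S)-5-acetoxy-6-(benzoyloxy)-3,4-dihydroxycyclohex-1-en-1-yl]methyl benzoate (target), via cyclic orthoacetate 14 (not isolated)
Conditions: MeC(OMe)3, camphor-10-sulfonic acid (cat.), MeCN, rt; then 80% aq AcOH, rt
Reagents that add atoms: trimethyl orthoacetate COC(C)(OC)OC; water O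
Why: Orthoester exchange picks out the only cis-diol (C3/C4) as the five-membered cyclic orthoacetate 14, and its mild regioselective hydrolysis follows the established rule that the ester ends up on the axial oxygen, which here is O3 because allylic 1,2-strain with the C1 side chain holds the C2 benzoate pseudoaxial and hence O3 axial and O4 and O5 equatorial, the same axial-equatorial-equatorial triol pattern that gives 2-O-acetates from rhamnopyranosides.

Compound list
1 | (R)-4-(tert-butyldimethylsilyloxy)cyclopent-2-en-1-one | O=C1C=C[C@H](O[Si](C)(C)C(C)(C)C)C1 | starting material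
2 | (2S,3R,4R)-4-(tert-butyldimethylsilyloxy)-2,3-dihydroxycyclopentan-1-one (cis-diol trans to the silyl ether) | O[C@H]1[C@@H](O)[C@H](O[Si](C)(C)C(C)(C)C)CC1=O | intermediate
3 | (3aS,6R,6aR)-6-(tert-butyldimethylsilyloxy)-2,2-dimethyltetrahydro-4H-cyclopenta[d][1,3]dioxol-4-one (carbonyl is C2) | CC1(C)O[C@H]2[C@@H](O1)[C@H](O[Si](C)(C)C(C)(C)C)CC2=O | intermediate
4 | ethyl diazoacetate | CCOC(=O)C=[N+]=[N-] | starting material
5 | diazonium betaine, adduct of the diazo carbon of 4 to the C2 carbonyl of 3, drawn without the BF3 on its oxide | CC1(C)O[C@H]2[C@@H](O1)[C@H](O[Si](C)(C)C(C)(C)C)CC2([O-])C([N+]#N)C(=O)OCC | intermediate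
6 | ethyl (3aS,7R,7aR)-7-(tert-butyldimethylsilyloxy)-4-hydroxy-2,2-dimethyl-3a,6,7,7a-tetrahydro-1,3-benzodioxole-5-carboxylate (enol of the β-keto ester; ester on C1, enol OH on C2) | CC1(C)O[C@H]2[C@@H](O1)[C@H](O[Si](C)(C)C(C)(C)C)CC(C(=O)OCC)=C2O | intermediate
7 | ethyl (3aS,7R,7aR)-7-(tert-butyldimethylsilyloxy)-2,2-dimethyl-4-oxo-5-(phenylselanyl)hexahydro-1,3-benzodioxole-5-carboxylate (C1 epimers) | CC1(C)O[C@H]2[C@@H](O1)[C@H](O[Si](C)(C)C(C)(C)C)CC([Se]c3ccccc3)(C(=O)OCC)C2=O | intermediate
8 | selenoxide of 7, the 5-(phenylseleninyl) compound | CC1(C)O[C@H]2[C@@H](O1)[C@H](O[Si](C)(C)C(C)(C)C)CC([Se](=O)c3ccccc3)(C(=O)OCC)C2=O | intermediate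
9 | ethyl (3aS,7R,7aR)-7-(tert-butyldimethylsilyloxy)-2,2-dimethyl-4-oxo-3a,4,7,7a-tetrahydro-1,3-benzodioxole-5-carboxylate | CC1(C)O[C@H]2[C@@H](O1)[C@H](O[Si](C)(C)C(C)(C)C)C=C(C(=O)OCC)C2=O | intermediate
10 | (3aR,4R,7R,7aR)-7-(tert-butyldimethylsilyloxy)-5-(hydroxymethyl)-2,2-dimethyl-3a,4,7,7a-tetrahydro-1,3-benzodioxol-4-ol (C2 OH cis to the dioxolane) | CC1(C)O[C@H]2[C@@H](O1)[C@H](O[Si](C)(C)C(C)(C)C)C=C(CO)[C@H]2O | intermediate
11 | [(3aR,4R,7R,7aR)-7-(tert-butyldimethylsilyloxy)-4-hydroxy-2,2-dimethyl-3a,4,7,7a-tetrahydro-1,3-benzodioxol-5-yl]methyl benzoate | CC1(C)O[C@H]2[C@@H](O1)[C@H](O[Si](C)(C)C(C)(C)C)C=C(COC(=O)c3ccccc3)[C@H]2O | intermediate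
12 | [(3aR,4S,7R,7aR)-4-(benzoyloxy)-7-(tert-butyldimethylsilyloxy)-2,2-dimethyl-3a,4,7,7a-tetrahydro-1,3-benzodioxol-5-yl]methyl benzoate (C2 benzoate trans to the dioxolane) | CC1(C)O[C@H]2[C@@H](O1)[C@H](O[Si](C)(C)C(C)(C)C)C=C(COC(=O)c3ccccc3)[C@@H]2OC(=O)c3ccccc3 | intermediate
13 | [(3R,4S,5S,6S)-6-(benzoyloxy)-3,4,5-trihydroxycyclohex-1-en-1-yl]methyl benzoate | O[C@H]1[C@@H](O)[C@H](O)C=C(COC(=O)c2ccccc2)[C@@H]1OC(=O)c1ccccc1 | intermediate
14 | [(3aR,4S,7R,7aS)-4-(benzoyloxy)-7-hydroxy-2-methoxy-2-methyl-3a,4,7,7a-tetrahydro-1,3-benzodioxol-5-yl]methyl benzoate (C3/C4 cyclic orthoacetate) | COC1(C)O[C@H]2[C@@H](O1)[C@H](O)C=C(COC(=O)c3ccccc3)[C@@H]2OC(=O)c3ccccc3 | intermediate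
15 | [(3R,4S,5S,6S)-5-acetoxy-6-(benzoyloxy)-3,4-dihydroxycyclohex-1-en-1-yl]methyl benzoate, CNP0213675.1 | CC(=O)O[C@H]1[C@@H](O)[C@H](O)C=C(COC(=O)c2ccccc2)[C@@H]1OC(=O)c1ccccc1 | target

Total step count: 9. Longest linear sequence: 9 steps (1 to 15).

Steps most likely to fail

Step 3. The Lewis acid may open the acetonide or trigger loss of silanol from the β-silyloxy ketone before the diazo ester has added. Migration may also not be fully selective for C6. The fallback splits the insertion into an addition under basic conditions and a separate metal-carbene shift, with the same two bonds formed. Setting out from 3, ethyl diazoacetate 4 is deprotonated with LiN(iPr)2 in THF at −78 °C in the presence of the ketone. Aldol-type addition to the face opposite the dioxolane gives the α-diazo-β-hydroxy ester F1. Catalytic Rh2(OAc)4 in CH2Cl2 at rt then expels nitrogen, and the rhodium carbene takes up the electron-richer C6 by a 1,2-shift. This comes back to the route at 6.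

Step 4. The doubly activated enone may tautomerise through its acidic C5 hydrogen, with loss of the C5 configuration and then of the C4 oxygen and the silanol on the way to an aromatic ring. It may also pick up nucleophiles at C6 before it is reduced. The fallback reverses the order of reduction and elimination, so that this enone is never formed. Setting out from 7, isolated after the acid wash, NaBH4 in MeOH at −20 °C reduces the C2 ketone from the face opposite the dioxolane to give the β-hydroxy selenide F2. Oxidation with H2O2 and selenoxide elimination, which runs away from the carbinol carbon and toward C6, give the hydroxy enoate F3. Reduction of its ester with iBu2AlH comes back to the route at 10.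

Step 9. Hydrolysis of the orthoacetate may discriminate poorly between O3 and O4 if the half-chair is more mobile than expected. The acetyl group may also wander from O3 to the cis O4. The fallback blocks O4 and O5 together before acetylation. Setting out from 13, butane-2,3-dione, HC(OMe)3 and catalytic camphor-10-sulfonic acid in MeOH give the butane-2,3-diacetal F4. This acetal forms under thermodynamic control only on the trans-diequatorial C4/C5 diol and leaves the C3 hydroxyl free. Ac2O, pyridine and 4-(dimethylamino)pyridine convert it into its C3 acetate F5. CF3CO2H/H2O then removes the diacetal and comes back to the route at 15.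

Further compounds
F1 | step 3 | ethyl 2-diazo-2-[(6R)-6-(tert-butyldimethylsilyloxy)-4-hydroxy-2,2-dimethyltetrahydro-4H-cyclopenta[d][1,3]dioxol-4-yl]acetate, tertiary C2 hydroxyl cis to the dioxolane | CC1(C)O[C@H]2[C@@H](O1)[C@H](O[Si](C)(C)C(C)(C)C)C[C@]2(O)C(=[N+]=[N-])C(=O)OCC
F2 | step 4 | ethyl 7-(tert-butyldimethylsilyloxy)-4-hydroxy-2,2-dimethyl-5-(phenylselanyl)hexahydro-1,3-benzodioxole-5-carboxylate, C2 hydroxyl cis to the dioxolane, C1 epimers | CC1(C)O[C@H]2[C@@H](O1)[C@H](O[Si](C)(C)C(C)(C)C)CC([Se]c3ccccc3)(C(=O)OCC)[C@H]2O
F3 | step 4 | ethyl 7-(tert-butyldimethylsilyloxy)-4-hydroxy-2,2-dimethyl-3a,4,7,7a-tetrahydro-1,3-benzodioxole-5-carboxylate, C2 hydroxyl cis to the dioxolane | CC1(C)O[C@H]2[C@@H](O1)[C@H](O[Si](C)(C)C(C)(C)C)C=C(C(=O)OCC)[C@H]2O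
F4 | step 9 | C4,C5-O-(2,3-dimethoxybutane-2,3-diyl) acetal of 13, both acetal carbons S with axial methoxy groups, C3 hydroxyl free | O[C@H]1[C@H]2O[C@](C)(OC)[C@@](C)(OC)O[C@@H]2C=C(COC(=O)c3ccccc3)[C@@H]1OC(=O)c3ccccc3
F5 | step 9 | C3 acetate of F4 | CC(=O)O[C@H]1[C@H]2O[C@](C)(OC)[C@@](C)(OC)O[C@@H]2C=C(COC(=O)c3ccccc3)[C@@H]1OC(=O)c3ccccc3
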